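The flasks hold 20.0 µM of catalyst L against 10 mM of substrate Q, and L is also bound as Q.L and L.D.

the same everywhere: L 0.2 mol%; D 73 µM; time 2.5 h

| run | Q | X | remark |
|---|---|---|---|
| violet | 10 mM | 1.30 equiv | everything together at the start |
| grey | 10 mM (in portions, 5, over 2.0 h) | 1.30 equiv | first portion at the start, last at 2.0 h |
| blue | 10 mM (fed, over 30 min) | 1.30 equiv | all else is in the flask from the start; the feed brings no volume worth counting |
| red | 10 mM (fed, over 2.0 h) | 1.30 equiv | all else is in the flask from the start; the feed brings no volume worth counting |
| teal | 10 mM | 1.30 equiv (fed, over 2.0 h) | all else is in the flask from the start; the feed brings no volume worth counting |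

    Q + L ⇌ Q.L, settled at all times (K1 = 191 /M)
    L + D ⇌ L.D, settled at all times (K2 = 11300 /M)
    Q + X + L → L + J (k3 = 4.10 × 10⁵ /M²/h)
    2 Q → Q2 (k4 = 1.45 /M/h)

- a species is counted by the Q in it: one Q2 counts as two
- where a step has two of a species, its rate is k times that concentration squared, and two are used at each turn
- run time (violet): 2.5 h

- the best flask by share of J in J plus Q2; "all alike" if 1.5 percentage points covers them all (violet / grey / blue / red / teal / all alike)
- share of J in J plus Q2 at the end, violet
- share of J in J plus Q2 at the end, grey
- share of J in J plus Q2 at the end, blue
- share of J in J plus Q2 at the end, red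
- share of J in J plus Q2 at the end, teal

In violet at the start, free L, Q.L and L.D stand at balance as 1 to 1.9 to 0.82, so the free share of L is 26.8%. My own reckoning starts from the half-life of Q by the catalysed step, 6.5 h with L as charged. Turned into a lifetime and divided by the free share, it becomes 35.0 h. By the step to Q2, the lifetime of Q at 10 mM is 34.5 h.

The second lifetime divided by the first is 0.984 for violet at the start. This is the quantity to carry, the route ratio ρ, the Q going to J per Q going to Q2 at that moment, a selectivity factor. The share of J, ρ over one plus ρ, is 49.6% for violet. Because the run of 2.5 h is short against both lifetimes , Q and X stay close to what has gone in, and ρ can be reckoned from the levels fed.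

Q2 forms on Q squared, so the level that counts in a fed flask is the mean of Q weighted by Q. That level is 9.63 mM in blue, 7.78 mM in red and 7.33 mM in grey. The shares are then 51.0%, 58.8% and 60.8%. Teal holds Q close to 10 mM, but its X averages 60.0% of the charge over the run, so ρ becomes 0.591 and the share 37.1%. Grey stands highest.

The forecast also named grey, with 52% for violet, 63.4% for grey, 53.4% for blue, 61.3% for red and 38.5% for teal, on the ground “Selectivity therefore depends on keeping Q low”. Its shares lie above my reckoning .

The simulation gives 51.9% for violet, 63.4% for grey, 53.4% for blue, 61.4% for red and 38.6% for teal, with grey best.

In teal at 2.50 h, the readings of J over Q2 give 0.628, against the reckoned ρ of 0.591. The neighbour of teal has L cut to 0.08 mol% and its other charges unchanged. With the same free share, ρ falls in step with the loading to 0.236, a share of 19.1%. That neighbour ends with J at 1.66% and Q2 at 6.68% of the Q charged, a share of 19.9%.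

The constants used here stand for no real mixture; the run is a simulation.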